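## The problem

Compound 16 is an achiral, fully substituted benzene (ring A). It carries a 2-(3-methoxyphenyl)ethyl chain at C1, 4-hydroxybenzyl groups at C2, C4 and C6, a free hydroxyl at C3 and a methoxy group at C5. There is no stereocentre, so the whole difficulty is regiochemical. Six ring positions must be filled without ambiguity (C2 and C6 carry the same group but are not equivalent), and the two ring A oxygens must end up differentiated as OH and OMe. Electrophilic benzylation of a preformed resorcinol could not tell C2, C4 and C6 apart and would over-alkylate, so the substituents are better built in together with the ring. The four phenols and the doubly benzylic methylenes make 16 prone to oxidation towards quinone methides. The 4-hydroxyphenyl oxygens are therefore best carried as benzyl ethers that leave in a final neutral hydrogenolysis, which spares the two methyl ethers. The enabling feature is the C3–C4–C5–C6 segment: oxygens at C3 and C5 in a 1,3 relation, carbon C4 between them and a carbon substituent at C6. This is the imprint of a 2,4-disubstituted acetoacetate read as its bis-enol ether, a 1,3-dioxygenated diene. The remaining atoms C1 and C2 then have the pattern of an alkyne, and the C2 benzylic carbon can be carried as a ketone that activates this alkyne and is reduced afterwards.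

## Retrosynthesis

**16 from 15.** The three O–benzyl bonds are cut last. Tris(benzyl ether) 15 keeps the oxidation-prone phenols masked through all acidic, basic and thermal steps. The forward reaction only has to cleave benzyl aryl ethers without touching diarylmethane C–C bonds or methyl ethers, which hydrogenolysis over Pd/C does.

**15 from 14.** The C2 benzylic methylene is traced back to the diaryl ketone 14. Against a direct C2–benzyl bond formation on a finished ring, this cut turns the C2 substituent into the group that activates the dienophile one step earlier. The forward step is a deoxygenation of an electron-rich, ortho-hydroxylated benzophenone, for which ionic hydrogenation is suited.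

**14 from 12 and 6 (key disconnection).** Ring A is opened at C6–C1 and C2–C3. This gives the vinylogous ketene acetal 12 (C3 to C6 with both oxygens and two benzyl groups) and the ynone 6 (C1, C2, the aroyl group and the whole phenethyl chain). A cut of single benzyl groups from an intact ring would leave a regiochemistry problem at every step; here all six substituents arrive in two acyclic pieces of matched polarity. Cycloadduct 13 carries a mixed methyl silyl ketal at C3, so aromatization by loss of methanol leaves OH at C3 and OMe at C5 with no separate differentiation step. The forward reaction must be regioselective (diene terminus to the alkyne carbon remote from the carbonyl) and must tolerate a fully substituted diene.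

**12 from 11 and 10.** The O–Si bond and then the enol ether O–CH3 unit are removed, leading through the 3-methoxy enoate 11 to the β-keto ester 10. The precursor is an ordinary 2,4-disubstituted acetoacetate. The forward steps are O-methylation through the ketal and γ-deprotonation with O-silylation.

**10 from 9, 7 and 8.** The C2–benzyl and C4–benzyl bonds of 10 are cut to methyl acetoacetate 7 and two equivalents of 4-benzyloxybenzyl chloride 8, by way of the mono-C2-benzylated ester 9. Alkylating C2 first lets the cheap ester 7 be used in excess to suppress double alkylation. The second benzyl group then enters at the methyl carbon through the dianion.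

**6 from 4 and 5; 4 from 3, 1 and 2.** The acyl–alkyne bond of 6 is cut to the terminal alkyne 4 and 4-benzyloxybenzoyl chloride 5 (acyl Sonogashira coupling). This saves the oxidation step that an aldehyde addition would require. Alkyne 4 is cut at its benzylic–propargylic bond to 3-methoxybenzyl bromide 2 and 1-(trimethylsilyl)propyne 1, with silyl alkyne 3 as the alkylation product. The silyl group keeps the alkylation at the propargylic carbon.

## Roads not taken

**Alternative 1: Catellani double ortho-benzylation with Heck termination.**
- Cut: the C2–benzyl, C6–benzyl and C1–vinyl bonds at once. Ring A goes back to aryl iodide A1 (iodine at C1, hydrogen at C2 and C6, C3 as methoxymethyl ether, the C4 benzyl and C5 methoxy in place), two equivalents of 4-benzyloxybenzyl bromide A2 and 3-methoxystyrene A3.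
- Forward key step: under Pd(OAc)2, a triarylphosphine, norbornene and Cs2CO3, both ortho C–H bonds would be alkylated and the sequence would end with a Heck reaction to give stilbene A4. One hydrogenation would then saturate the alkene and remove the benzyl ethers, and acid would free the C3 hydroxyl to give 16.
- Merits: four components and three C–C bonds in one flask, use of the identical C2 and C6 groups, no carbonyl to reduce, and the shortest endgame of all the plans.
- Weak points: A1 is a 3,5-disubstituted iodoarene, so each ortho C–H bond lies between the iodine-bearing carbon and an oxygen-bearing carbon. Palladacycle formation at such flanked sites is slow, and meta-substituted iodides usually react only at the open side. Benzylic bromides are far less established as ortho-alkylating partners than simple primary alkyl halides, compete with the aryl iodide for zerovalent palladium and can alkylate the electron-rich rings directly. The Heck step would have to occur at a 2,6-dibenzylated arylpalladium. A1 also needs its own multistep synthesis, with a benzyl group placed between two differentiated oxygens.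
- Comparison: in convergence and in the number of steps after the key step this road is better. The chosen plan sets against it that every substituent position is fixed by ring construction from acyclic parts of matched polarity, and that no C–H functionalization at doubly flanked sites is required.

**Alternative 2: conjunctive coupling to insert the two-carbon bridge.**
- Cut: the C1–Ca and Cb–ring B bonds of the ethylene bridge. The precursors are the fully substituted ring A bromide A5, vinylboronic acid pinacol ester A6 and 3-methoxyphenyl triflate A7.
- Forward key step: the aryllithium from A5 adds to A6 to form a boronate complex. Pd(OAc)2 with a ferrocenyl bisphosphine and A7 then induces 1,2-migration of ring A from boron to Ca while the arylpalladium species delivers ring B to Cb, giving the benzylic boronate A8. Protodeboronation and hydrogenolysis would follow.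
- Merits: mild conditions, both bridge bonds made at once, and easy late variation of ring B.
- Weak points: the real problem, a hexasubstituted ring with the correct oxygen pattern, is left untouched inside A5, which would itself call for a ring synthesis of the kind chosen here. The migrating aryl group has two ortho benzyl substituents, which hinders the metallate shift. The aryllithium sits beside two diarylmethane methylenes whose protons can quench it. A boron-bearing stereocentre is created only to be erased, costing a protodeboronation at a congested benzylic carbon.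
- Comparison: this road is better only where analogues in ring B are wanted. The chosen plan brings the bridge carbons in with ynone 6 from cheap parts and spends no step on a transient stereocentre.

**Alternative 3: acylpyrone Diels–Alder with a methoxyalkyne and loss of carbon dioxide.**
- Cut: the C4–C5 and C1–C6 bonds. Ring A comes from 2-pyrone A9 (3-aroyl, 4-benzyloxy, 5-benzyl, 6-phenethyl) and 1-methoxyalkyne A10.
- Forward key step: an inverse-demand [4+2] cycloaddition followed by extrusion of carbon dioxide would give A11, with the ketone at C4. Ketone reduction and hydrogenolysis would then lead to 16.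
- Merits: aromatization by loss of carbon dioxide is irreversible and involves no choice of leaving group, since both ring A oxygens are fixed from the start (OMe from the alkyne, OBn on the pyrone). The polarity of the partners sets the regiochemistry, and A9 is a bench-stable solid-state type of diene.
- Weak points: the 4-alkoxy group donates into the pyrone and cancels much of the activation by the 3-aroyl group. The 5,6-disubstituted terminus is hindered. Pyrone–alkyne cycloadditions need high temperatures at which a 1-alkoxyalkyne is fragile. A10 is a sensitive ynol ether, and A9 needs a longer synthesis (pyrone assembly with regiocontrol at C5 and C6, C3 acylation, O-benzylation) than diene 12.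
- Comparison: this road equals the chosen plan in convergence and endgame length, and it is better in that the oxygen pattern does not depend on which group leaves on aromatization. The chosen plan sets against it a normal-demand pairing of an electron-rich diene with an electron-poor ynone, and precursors three and four steps from commodity chemicals.

Key step: step 8

Remark on the chemistry: enoate 11 is drawn as its E isomer and diene 12 as its 1Z,3Z isomer. Other isomers would converge, because both isomers of 11 give the same dienolate and C1 of the diene loses its configuration in ring A. Compounds 1, 5 and 8 are taken to be commercially available.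

## Route

Step 1
Reactants: 1 1-(trimethylsilyl)propyne; 2 3-methoxybenzyl bromide
Product: 3 [4-(3-methoxyphenyl)but-1-yn-1-yl]trimethylsilane
Conditions: n-BuLi, THF, −78 °C; then 2, −78 °C to rt
Reagents that add atoms: none
Why: Propargylic lithiation of the silyl-capped propyne followed by SN2 alkylation with the benzylic bromide; the silyl group blocks the alkyne terminus and keeps attack at the propargylic carbon, so little allene is expected.

Step 2
Reactants: 3 [4-(3-methoxyphenyl)but-1-yn-1-yl]trimethylsilane
Product: 4 1-(but-3-yn-1-yl)-3-methoxybenzene
Conditions: K2CO3 (cat.), MeOH, rt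
Reagents that add atoms: none
Why: Methanolysis of the alkynyl C–Si bond under mild base is a standard protodesilylation and touches nothing else in the molecule.

Step 3
Reactants: 4 1-(but-3-yn-1-yl)-3-methoxybenzene; 5 4-(benzyloxy)benzoyl chloride
Product: 6 1-[4-(benzyloxy)phenyl]-5-(3-methoxyphenyl)pent-2-yn-1-one
Conditions: PdCl2(PPh3)2 (2 mol %), CuI (4 mol %), Et3N, THF, rt
Reagents that add atoms: none
Why: Acyl Sonogashira coupling: the aroyl chloride adds oxidatively to zerovalent palladium, the copper acetylide transmetalates and reductive elimination gives the ynone; at room temperature an electron-rich aroylpalladium should not decarbonylate.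

Step 4
Reactants: 7 methyl acetoacetate; 8 4-(benzyloxy)benzyl chloride
Product: 9 methyl 2-[4-(benzyloxy)benzyl]-3-oxobutanoate (racemic)
Conditions: 7 (2 equiv), K2CO3, NaI (cat.), acetone, reflux
Reagents that add atoms: none
Why: Acetoacetic ester C-alkylation of the potassium enolate by the benzylic halide (activated in situ as the iodide); the excess of cheap 7 should suppress double alkylation.

Step 5
Reactants: 9 methyl 2-[4-(benzyloxy)benzyl]-3-oxobutanoate; 8 4-(benzyloxy)benzyl chloride
Product: 10 methyl 2-[4-(benzyloxy)benzyl]-5-[4-(benzyloxy)phenyl]-3-oxopentanoate (racemic)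
Conditions: NaH, THF, 0 °C; n-BuLi, 0 °C; then 8, 0 °C to rt; 1 M HCl
Reagents that add atoms: none
Why: Huckin–Weiler dianion alkylation: after the enolate is formed at C2, the second deprotonation occurs at the methyl group, and this more reactive γ-carbanion is alkylated by the benzylic chloride while C2 stays untouched.

Step 6
Reactants: 10 methyl 2-[4-(benzyloxy)benzyl]-5-[4-(benzyloxy)phenyl]-3-oxopentanoate
Product: 11 methyl (2E)-2-[4-(benzyloxy)benzyl]-5-[4-(benzyloxy)phenyl]-3-methoxypent-2-enoate
Conditions: HC(OMe)3, conc. H2SO4 (cat.), CH2Cl2, rt to 40 °C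
Reagents that add atoms: trimethyl orthoformate, COC(OC)OC
Why: Acid-catalysed ketalization of the ketone by the orthoformate and loss of methanol into conjugation with the ester gives the β-methoxy enoate, the standard entry to 2-alkyl-3-methoxy enoates; benzyl aryl ethers are inert to catalytic acid.

Step 7
Reactants: 11 methyl (2E)-2-[4-(benzyloxy)benzyl]-5-[4-(benzyloxy)phenyl]-3-methoxypent-2-enoate
Product: 12 {[(1Z,3Z)-2-[4-(benzyloxy)benzyl]-5-[4-(benzyloxy)phenyl]-1,3-dimethoxypenta-1,3-dien-1-yl]oxy}trimethylsilane
Conditions: LiN(i-Pr)2, THF, −78 °C; then Me3SiCl, −78 °C to rt; used crude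
Reagents that add atoms: chlorotrimethylsilane, C[Si](C)(C)Cl
Why: Kinetic γ-deprotonation at the C4 methylene, which lies cis to the ester carbonyl, gives the extended dienolate, and the hard silyl chloride traps it on oxygen as the vinylogous silyl ketene acetal; the C4 benzyl group should settle trans to the substituted C2 (3Z), the geometry needed for cycloaddition.

Step 8
Reactants: 12 {[(1Z,3Z)-2-[4-(benzyloxy)benzyl]-5-[4-(benzyloxy)phenyl]-1,3-dimethoxypenta-1,3-dien-1-yl]oxy}trimethylsilane; 6 1-[4-(benzyloxy)phenyl]-5-(3-methoxyphenyl)pent-2-yn-1-one
Product: 14 [4-(benzyloxy)phenyl]{3,5-bis[4-(benzyloxy)benzyl]-2-hydroxy-4-methoxy-6-[2-(3-methoxyphenyl)ethyl]phenyl}methanone, via cyclohexa-1,4-diene cycloadduct 13 (not isolated)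
Conditions: 12 (2 equiv), toluene, 110 °C, sealed tube; then 1 M HCl, THF, rt
Reagents that add atoms: none
Why: Diene 12 is a vinylogous ketene acetal whose two oxygen donors raise the HOMO and put its largest coefficient on the CH terminus (future C6), while the LUMO of ynone 6 is largest on the alkyne carbon remote from the carbonyl (future C1), so the C6–C1 bond leads in a strongly asynchronous normal-demand [4+2] cycloaddition. In the stepwise limit this is a Mukaiyama–Michael addition followed by closure of the allenolate carbon (future C2) onto the silyloxy-oxocarbenium carbon (future C3). Ring A is thus closed in a six-membered [4+2] mode, or 6-exo-trig in the stepwise picture, giving the 1,4-cyclohexadiene 13 with a mixed methyl silyl ketal at C3 and a hydrogen at C6. On acid work-up the more basic methoxy oxygen of the ketal is protonated or the O–Si bond is hydrolysed; either path expels methanol, the C6 hydrogen is lost and the silyl ether is cleaved, so C3 emerges as the phenol and C5 keeps its methoxy group. The closest known reaction type is the Diels–Alder reaction of 1-alkoxy-1-silyloxy-3-alkoxybutadienes with acetylenic ketones and esters followed by eliminative aromatization. No stereocentre survives, since both sp3 centres of 13 are erased. The selectivity needed is regiochemical and is secured by the donor pattern of the diene against the acceptor pattern of the ynone; the 3Z geometry keeps the C6 benzyl group on the outside of the s-cis diene. The hydrogen bond between the new C3 hydroxyl and the C2 carbonyl adds driving force for aromatization.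

Step 9
Reactants: 14 [4-(benzyloxy)phenyl]{3,5-bis[4-(benzyloxy)benzyl]-2-hydroxy-4-methoxy-6-[2-(3-methoxyphenyl)ethyl]phenyl}methanone
Product: 15 2,4,6-tris[4-(benzyloxy)benzyl]-3-methoxy-5-[2-(3-methoxyphenyl)ethyl]phenol
Conditions: Et3SiH (5 equiv), CF3CO2H/CH2Cl2 (1:4), 0 °C to rt
Reagents that add atoms: none
Why: Ionic hydrogenation: the protonated diaryl ketone accepts hydride from the silane, the resulting diarylmethanol ionizes to a cation stabilized by the 4-benzyloxyphenyl ring and the ortho hydroxyl, and a second hydride transfer gives the methylene; the excess silane also scavenges any benzyl cation, so the benzyl ethers should largely survive.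

Step 10
Reactants: 15 2,4,6-tris[4-(benzyloxy)benzyl]-3-methoxy-5-[2-(3-methoxyphenyl)ethyl]phenol
Product: 16 2,4,6-tris(4-hydroxybenzyl)-3-methoxy-5-[2-(3-methoxyphenyl)ethyl]phenol (CNP0285788.0)
Conditions: H2 (1 atm), 10% Pd/C, EtOAc/MeOH, rt
Reagents that add atoms: none
Why: Hydrogenolysis of the three benzyl aryl ethers over Pd/C is neutral and leaves methyl ethers, diarylmethane C–C bonds and the arenes intact.

## Compound list

1 | 1-(trimethylsilyl)propyne | CC#C[Si](C)(C)C | starting material
2 | 3-methoxybenzyl bromide | COc1cccc(CBr)c1 | starting material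
3 | [4-(3-methoxyphenyl)but-1-yn-1-yl]trimethylsilane | COc1cccc(CCC#C[Si](C)(C)C)c1 | intermediate
4 | 1-(but-3-yn-1-yl)-3-methoxybenzene | COc1cccc(CCC#C)c1 | intermediate
5 | 4-(benzyloxy)benzoyl chloride | O=C(Cl)c1ccc(OCc2ccccc2)cc1 | starting material
6 | 1-[4-(benzyloxy)phenyl]-5-(3-methoxyphenyl)pent-2-yn-1-one | O=C(C#CCCc1cccc(OC)c1)c1ccc(OCc2ccccc2)cc1 | intermediate
7 | methyl acetoacetate | COC(=O)CC(C)=O | starting material
8 | 4-(benzyloxy)benzyl chloride | ClCc1ccc(OCc2ccccc2)cc1 | starting material
9 | methyl 2-[4-(benzyloxy)benzyl]-3-oxobutanoate (racemic) | COC(=O)C(Cc1ccc(OCc2ccccc2)cc1)C(C)=O | intermediate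
10 | methyl 2-[4-(benzyloxy)benzyl]-5-[4-(benzyloxy)phenyl]-3-oxopentanoate (racemic) | COC(=O)C(Cc1ccc(OCc2ccccc2)cc1)C(=O)CCc1ccc(OCc2ccccc2)cc1 | intermediate
11 | methyl (2E)-2-[4-(benzyloxy)benzyl]-5-[4-(benzyloxy)phenyl]-3-methoxypent-2-enoate | COC(=O)/C(Cc1ccc(OCc2ccccc2)cc1)=C(/OC)CCc1ccc(OCc2ccccc2)cc1 | intermediate
12 | {[(1Z,3Z)-2-[4-(benzyloxy)benzyl]-5-[4-(benzyloxy)phenyl]-1,3-dimethoxypenta-1,3-dien-1-yl]oxy}trimethylsilane | CO/C(O[Si](C)(C)C)=C(Cc1ccc(OCc2ccccc2)cc1)/C(OC)=C/Cc1ccc(OCc2ccccc2)cc1 | intermediate
13 | [4-(benzyloxy)phenyl]{3,5-bis[4-(benzyloxy)benzyl]-4,6-dimethoxy-2-[2-(3-methoxyphenyl)ethyl]-6-[(trimethylsilyl)oxy]cyclohexa-1,4-dien-1-yl}methanone (racemic mixture of diastereomers, not isolated) | COC1(O[Si](C)(C)C)C(Cc2ccc(OCc3ccccc3)cc2)=C(OC)C(Cc2ccc(OCc3ccccc3)cc2)C(CCc2cccc(OC)c2)=C1C(=O)c1ccc(OCc2ccccc2)cc1 | intermediate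
14 | [4-(benzyloxy)phenyl]{3,5-bis[4-(benzyloxy)benzyl]-2-hydroxy-4-methoxy-6-[2-(3-methoxyphenyl)ethyl]phenyl}methanone | COc1cccc(CCc2c(C(=O)c3ccc(OCc4ccccc4)cc3)c(O)c(Cc3ccc(OCc4ccccc4)cc3)c(OC)c2Cc2ccc(OCc3ccccc3)cc2)c1 | intermediate
15 | 2,4,6-tris[4-(benzyloxy)benzyl]-3-methoxy-5-[2-(3-methoxyphenyl)ethyl]phenol | COc1cccc(CCc2c(Cc3ccc(OCc4ccccc4)cc3)c(O)c(Cc3ccc(OCc4ccccc4)cc3)c(OC)c2Cc2ccc(OCc3ccccc3)cc2)c1 | intermediate
16 | 2,4,6-tris(4-hydroxybenzyl)-3-methoxy-5-[2-(3-methoxyphenyl)ethyl]phenol | COc1cccc(CCc2c(Cc3ccc(O)cc3)c(O)c(Cc3ccc(O)cc3)c(OC)c2Cc2ccc(O)cc2)c1 | target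

## Step count and risks

Total: 10 steps. Longest linear sequence: 7 steps (steps 4 to 10, from methyl acetoacetate 7). The ynone branch (steps 1 to 3) joins at step 8.

**Step 8 (key step).** The diene terminus and the alkyne carbon that must join are both substituted, so the cycloaddition may be slow. Thermal decay of 12 (silyl shift from oxygen to carbon, hydrolysis) or addition of the diene to the ketone carbonyl could then outrun it. Aromatization could also partly proceed by loss of silanol, which would leave a methyl ether at C3. Fallback: setting out from 12 and 6, the two bonds would be made in separate ionic steps. BF3·OEt2 in CH2Cl2 at −78 °C should bring about a vinylogous Mukaiyama–Michael addition and give, after aqueous work-up, the open-chain keto ester methyl 2,4-bis[4-(benzyloxy)benzyl]-7-[4-(benzyloxy)phenyl]-3-methoxy-5-[2-(3-methoxyphenyl)ethyl]-7-oxohepta-2,5-dienoate F1 (racemic, alkene isomers). NaOMe in MeOH would then deprotonate the doubly vinylogous CH, and Claisen-type attack of the enone α-carbon on the ester would close ring A with loss of methanol. Tautomerization rejoins the route at 14. In this variant the C3 oxygen is the former ester carbonyl oxygen, so the OH/OMe pattern no longer depends on which group leaves.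

**Step 7.** Deprotonation of the tetrasubstituted enoate may be incomplete or misdirected towards the C2 benzylic methylene, silylation may occur on carbon, and the ketene acetal may hydrolyse during isolation. Fallback: setting out from 10, soft enolization with Me3SiOTf and Et3N (no lithium amide, and step 6 is bypassed as well) should give the bis(silyl) diene 2-[4-(benzyloxy)benzyl]-5-[4-(benzyloxy)phenyl]-1-methoxy-1,3-bis[(trimethylsilyl)oxy]penta-1,3-diene F2. Its cycloaddition with 6 and acid work-up would give the resorcinol ketone [4-(benzyloxy)phenyl]{3,5-bis[4-(benzyloxy)benzyl]-2,4-dihydroxy-6-[2-(3-methoxyphenyl)ethyl]phenyl}methanone F3. MeI and K2CO3 in acetone should methylate only the C5 hydroxyl, because the C3 hydroxyl is tied up in a hydrogen bond to the C2 carbonyl. This rejoins the route at 14.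

**Step 9.** The diarylmethyl cation may be captured intramolecularly by the 3-methoxyphenyl ring of the C1 chain (Friedel–Crafts closure of a seven-membered ring) in competition with hydride transfer. The acid may also cause partial loss of benzyl ethers with re-benzylation of the electron-rich rings. Fallback: setting out from 14, acylation with ClCO2Et and Et3N would give the aryl carbonate 2-[4-(benzyloxy)benzoyl]-4,6-bis[4-(benzyloxy)benzyl]-5-methoxy-3-[2-(3-methoxyphenyl)ethyl]phenyl ethyl carbonate F4. NaBH4 in THF/H2O reduces the ketone, the alkoxide takes over and expels the carbonate, and the ortho-quinone methide so formed is reduced by borohydride under basic conditions without any free cation. This rejoins the route at 15.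

**Step 5.** Formation of the dianion of the C2-substituted keto ester may be incomplete, and proton exchange between product enolate and dianion may lead to alkylation at C2 or to double alkylation. Fallback: the order of the two benzylations is reversed. Setting out from 7, the dianion (NaH, then n-BuLi, THF, 0 °C) is alkylated with 8 to give methyl 5-[4-(benzyloxy)phenyl]-3-oxopentanoate F5. Alkylation of F5 at C2 with 8 (K2CO3, NaI, acetone) rejoins the route at 10.

## Further compounds

F1 | step 8 | methyl 2,4-bis[4-(benzyloxy)benzyl]-7-[4-(benzyloxy)phenyl]-3-methoxy-5-[2-(3-methoxyphenyl)ethyl]-7-oxohepta-2,5-dienoate (racemic, alkene isomers) | COC(=O)C(Cc1ccc(OCc2ccccc2)cc1)=C(OC)C(Cc1ccc(OCc2ccccc2)cc1)C(CCc1cccc(OC)c1)=CC(=O)c1ccc(OCc2ccccc2)cc1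
F2 | step 7 | 2-[4-(benzyloxy)benzyl]-5-[4-(benzyloxy)phenyl]-1-methoxy-1,3-bis[(trimethylsilyl)oxy]penta-1,3-diene | COC(O[Si](C)(C)C)=C(Cc1ccc(OCc2ccccc2)cc1)C(O[Si](C)(C)C)=CCc1ccc(OCc2ccccc2)cc1
F3 | step 7 | [4-(benzyloxy)phenyl]{3,5-bis[4-(benzyloxy)benzyl]-2,4-dihydroxy-6-[2-(3-methoxyphenyl)ethyl]phenyl}methanone | COc1cccc(CCc2c(C(=O)c3ccc(OCc4ccccc4)cc3)c(O)c(Cc3ccc(OCc4ccccc4)cc3)c(O)c2Cc2ccc(OCc3ccccc3)cc2)c1
F4 | step 9 | 2-[4-(benzyloxy)benzoyl]-4,6-bis[4-(benzyloxy)benzyl]-5-methoxy-3-[2-(3-methoxyphenyl)ethyl]phenyl ethyl carbonate | CCOC(=O)Oc1c(C(=O)c2ccc(OCc3ccccc3)cc2)c(CCc2cccc(OC)c2)c(Cc2ccc(OCc3ccccc3)cc2)c(OC)c1Cc1ccc(OCc2ccccc2)cc1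
F5 | step 5 | methyl 5-[4-(benzyloxy)phenyl]-3-oxopentanoate | COC(=O)CC(=O)CCc1ccc(OCc2ccccc2)cc1
A1 | alternative 1 | 2-[4-(benzyloxy)benzyl]-5-iodo-1-methoxy-3-(methoxymethoxy)benzene | COCOc1cc(I)cc(OC)c1Cc1ccc(OCc2ccccc2)cc1
A2 | alternative 1 | 4-(benzyloxy)benzyl bromide | BrCc1ccc(OCc2ccccc2)cc1
A3 | alternative 1 | 3-methoxystyrene | C=Cc1cccc(OC)c1
A4 | alternative 1 | 2,4,6-tris[4-(benzyloxy)benzyl]-1-methoxy-3-(methoxymethoxy)-5-[(E)-2-(3-methoxyphenyl)ethenyl]benzene | COc1cccc(/C=C/c2c(Cc3ccc(OCc4ccccc4)cc3)c(OCOC)c(Cc3ccc(OCc4ccccc4)cc3)c(OC)c2Cc2ccc(OCc3ccccc3)cc2)c1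
A5 | alternative 2 | 1-bromo-3-(benzyloxy)-2,4,6-tris[4-(benzyloxy)benzyl]-5-methoxybenzene | COc1c(Cc2ccc(OCc3ccccc3)cc2)c(Br)c(Cc2ccc(OCc3ccccc3)cc2)c(OCc2ccccc2)c1Cc1ccc(OCc2ccccc2)cc1
A6 | alternative 2 | vinylboronic acid pinacol ester | C=CB1OC(C)(C)C(C)(C)O1
A7 | alternative 2 | 3-methoxyphenyl trifluoromethanesulfonate | COc1cccc(OS(=O)(=O)C(F)(F)F)c1
A8 | alternative 2 | 2-{1-[3-(benzyloxy)-2,4,6-tris[4-(benzyloxy)benzyl]-5-methoxyphenyl]-2-(3-methoxyphenyl)ethyl}-4,4,5,5-tetramethyl-1,3,2-dioxaborolane (racemic) | COc1cccc(CC(B2OC(C)(C)C(C)(C)O2)c2c(Cc3ccc(OCc4ccccc4)cc3)c(OCc3ccccc3)c(Cc3ccc(OCc4ccccc4)cc3)c(OC)c2Cc2ccc(OCc3ccccc3)cc2)c1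
A9 | alternative 3 | 3-[4-(benzyloxy)benzoyl]-4-(benzyloxy)-5-[4-(benzyloxy)benzyl]-6-[2-(3-methoxyphenyl)ethyl]-2H-pyran-2-one | O=c1oc(CCc2cccc(OC)c2)c(Cc2ccc(OCc3ccccc3)cc2)c(OCc2ccccc2)c1C(=O)c1ccc(OCc2ccccc2)cc1
A10 | alternative 3 | 1-(benzyloxy)-4-(3-methoxyprop-2-yn-1-yl)benzene | COC#CCc1ccc(OCc2ccccc2)cc1
A11 | alternative 3 | [4-(benzyloxy)phenyl]{2-(benzyloxy)-3,5-bis[4-(benzyloxy)benzyl]-6-methoxy-4-[2-(3-methoxyphenyl)ethyl]phenyl}methanone | COc1cccc(CCc2c(Cc3ccc(OCc4ccccc4)cc3)c(OCc3ccccc3)c(C(=O)c3ccc(OCc4ccccc4)cc3)c(OC)c2Cc2ccc(OCc3ccccc3)cc2)c1
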